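**Numbering used throughout:** 1 sinapic acid; 2 methanol; 3 methyl sinapate; 4 pivaloyl chloride; 5 cinnamate partner; 6 benzyl bromide; 7 methyl 4-O-benzylsinapate; 8 4-O-benzylsinapyl alcohol; 9 chlorotriisopropylsilane; 10 styrene partner; 11 cyclobutane; 12 tetralin ester; 13 tetralin phenol alcohol; 14 tribenzyl silyl ether; 15 C2 carbinol; 16 SO3·pyridine; 17 pyridinium sulfate; 18 sodium sulfate; 19 sodium salt of the target; 20 target.

**Remarks on the chemistry (assumptions):**
- The hydrogen sulfate is carried as its sodium salt and protonated only in the last operation.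
- Tetralins are numbered as in the target (C1 = aryl-bearing carbon) in all names, esters included.
- The silyl ether is triisopropylsilyl rather than tert-butyldimethylsilyl. It is less Lewis basic towards the boron catalyst and should not migrate to the neighbouring alkoxide during the later benzylation.
- The sensitiser for the photocycloaddition is [Ir(ppy)2(dtbbpy)]PF6 (triplet energy near 49 kcal/mol, weak excited-state oxidant). The more energetic and more oxidising [Ir(dF(CF3)ppy)2(dtbbpy)]PF6 (near 61 kcal/mol) would also excite unbound 5 and the trialkoxystyrene 10 and could oxidise 10 to its radical cation.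
- One-electron oxidation alone cannot finish the ring expansion, because C4 must gain a hydrogen atom. A thiol hydrogen-atom shuttle is therefore added, making the step a redox-neutral isomerisation.

## Analysis of the target

Target 20 is a 1-aryl-1,2,3,4-tetrahydronaphthalene of the lyoniresinol type. Ring A is the fused arene C4a–C8a with methoxyls at C6 and C8 and a free phenol at C7; ring B is the carbocycle C1–C4; the pendant ring at C1 is 4-hydroxy-3,5-dimethoxyphenyl. Ring B carries three contiguous stereocentres: C1 (R, aryl), C2 (S, CH2OSO3H) and C3 (S, CH2OH). The substituents alternate between the two faces (1,2-trans, 2,3-trans), so all three can be equatorial; C4 is a methylene. The sensitive groups are the two hindered, easily oxidised 2,6-dimethoxyphenols, the doubly benzylic C1–H, and the primary alkyl hydrogen sulfate, which is strongly acidic, solvolyses under acid and turns every later intermediate into a salt. The synthesis is hard for three reasons: C2 and C3 lie remote from any directing heteroatom; the two hydroxymethyl arms differ only in their position relative to C1, yet only the C2 arm is sulfated; and the C1–C8a bond must be made next to the C8 methoxyl with the aryl group trans to the C2 arm. Both arenes have the same oxygenation pattern, so the skeleton is two C6–C3 units joined at C2–C3. The plan rests on the fact that the benzylic carbons C1 and C4 of these units are 1,4-related through C2–C3. With C1 bonded to C4, the four carbons form a head-to-head cinnamate–styrene cyclobutane, and moving C1 from C4 to the ortho carbon C8a of ring A converts that cyclobutane into ring B.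

## Retrosynthetic reasoning

**Sulfate and phenols (20 from 15).** The O–S bond and the three O–benzyl bonds are cut last. The sulfate is the most fragile and most polar group, so it is installed on carbinol 15 with 16 as the last bond-forming event. The benzyl ethers on both phenols and on the C3 arm are chosen because hydrogenolysis does not touch a sulfate monoester anion (18 to 19), after which only protonation remains. The forward sequence has to sulfate a single free hydroxyl and then unmask three others under neutral conditions.

**Arm differentiation (15 from 12).** Compound 15 needs a free C2 carbinol beside a protected C3 carbinol. This is traced to 12, where the C2 arm is a silyl ether and the C3 arm an ester, so the arms differ in oxidation state rather than by selective protection of a diol. Hydride reduction of 12 exposes the C3 carbinol and the ring A phenol (13), both are benzylated (14), and fluoride then frees the C2 arm alone (15).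

**Ring B (12 from 11).** The C1–C8a bond is cut and C1–C4 re-formed, giving cyclobutane 11. This is chosen over a cut at C2–C3 or C4–C4a because it leaves C2 and C3 untouched and uses about 26 kcal/mol of ring strain to drive formation of the crowded C1–C8a bond. The forward reaction must break the diaryl C1–C4 bond so that C1 becomes electrophilic and C4 ends as CH2. The two aryl groups are made electronically unequal for this purpose: a benzyl ether on the C1 aryl and a pivalate on the future ring A.

**Cyclobutane (11 from 5 and 10).** Both C2–C3 and C1–C4 are cut, giving cinnamate 5 and styrene 10. This disconnection creates the one permanent skeletal bond of the step (C2–C3) together with both permanent stereocentres, and it delivers the two arms already differentiated as ester and silyl ether. The forward reaction must be a crossed, head-to-head, all-trans [2+2] photocycloaddition with absolute control at the cinnamate α-carbon.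

**Partners (5 and 10 from 1).** Both come from 1 through 3. Ester 3 is acylated with 4 to give 5. Separately, 3 is benzylated with 6 to 7, reduced to allylic alcohol 8 and silylated with 9 to 10. These are five routine steps, so the risk of the route sits in steps 6 and 7.

## Alternatives that were turned down

**Alternative 1:** The disconnection cuts C2–C3 and C1–C8a in one oxidative operation, starting from two molecules of the imide (S)-4-benzyl-3-sinapoyloxazolidin-2-one A1. In the forward step a one-electron oxidant generates phenoxyl radicals from A1; two of them join at the carbons α to the carbonyls (C2–C3), and the other ring attacks one of the resulting quinone methides at C8a to give the 1-aryl-1,2-dihydronaphthalene bis-imide A2. In its favour, one step builds the whole skeleton from a single monomer at the phenol oxidation level of 20, and no phenol protection is needed; on step count it is clearly stronger than the chosen route. Against it, the radical–radical coupling takes place far from the auxiliaries, so control at C2 (and through it C1) is uncertain, and C–O and other C–C coupling modes of the phenoxyl radical compete. C3 is still sp2 in A2 and must be set by a later hydrogenation trans to the C2 substituent. The two arms are identical imides that differ only in conjugation. The chosen route is longer but sets C2 and C3 together under catalyst control and keeps the arms in different oxidation states from the first C–C bond on.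

**Alternative 2:** The disconnection cuts C4–C4a, with C1 present as an aryl ketone and the pendant ring still absent. In the forward step a Lewis acid activates the doubly acceptor-substituted cyclopropane of the aroyl cyclopropane lactone A3, and ring A carbon C4a opens it at the methylene to give the cis-fused keto lactone A4. In its favour, C3 comes from the chiral pool, arene opening of donor–acceptor cyclopropanes is established, and the lactone marks the arms (carbonyl on C2, OCH2 on C3); on precedent for the key bond and on arm differentiation it is at least equal to the chosen route. Against it, C4a is ortho to the deactivating ketone, which the Lewis acid deactivates further by chelation. After A4 the pendant aryl must be added to a hindered, enolisable β-keto lactone, the tertiary benzylic alcohol removed with control of C1, and the cis ring fusion corrected at C2. That is three stereochemical operations after the key step, whereas the chosen route has all carbons and the aryl group in place after two C–C bond-forming steps and only C1 left to set.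

**Alternative 3:** The disconnection cuts both C1–C8a and C1–aryl; C1 arrives as the aldehyde carbon of the acyclic aldehyde A5 and the pendant ring as 2,6-dimethoxyphenol A6. In the forward step a boron Lewis acid lets the aldehyde of A5 alkylate ring A at C8a; the resulting benzylic alcohol ionises and the C1 cation is captured by A6 para to its hydroxyl, giving tetralin A7. In its favour, it is convergent, the pendant ring enters late from a cheap unprotected phenol, the arms are already differentiated, and trans capture of a cyclic benzylic cation is well founded; on late-stage convergence and on precedent for C1 it is as good as or better than the chosen route. Against it, C2 and C3 must first be built in an acyclic aldehyde by separate auxiliary- or catalyst-controlled steps. The aldehyde α-centre (C2) can epimerise under the Lewis acid, and the cation can eliminate to a dihydronaphthalene or be captured ortho or at oxygen of A6. The free phenol of A7 also needs a further protection before sulfation. The chosen route makes C2–C3 and both stereocentres in one catalytic step from two cinnamyl units that are each two or three steps from 3.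

Key step: step 6

## Route

**Step 1**
Reactants: 1 sinapic acid; 2 methanol
Product: 3 methyl (E)-3-(4-hydroxy-3,5-dimethoxyphenyl)acrylate (methyl sinapate)
Conditions: MeOH, H2SO4 (cat.), reflux
Reagents that add atoms: methanol (2), CO
Why: Fischer esterification; the phenol and the conjugated E-alkene are stable to the acid.

**Step 2**
Reactants: 3 methyl sinapate; 4 pivaloyl chloride
Product: 5 methyl (E)-3-(3,5-dimethoxy-4-pivaloyloxyphenyl)acrylate
Conditions: PivCl, Et3N, 4-dimethylaminopyridine (cat.), CH2Cl2, 0 °C to rt
Reagents that add atoms: pivaloyl chloride (4), CC(C)(C)C(=O)Cl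
Why: Nucleophile-catalysed O-acylation of the hindered phenol. The pivalate makes the future ring A the poorer donor, which later directs the ring expansion and keeps the C3–C4 aryl/ester bond of 11 from ionising on the Lewis acid.

**Step 3**
Reactants: 3 methyl sinapate; 6 benzyl bromide
Product: 7 methyl (E)-3-(4-benzyloxy-3,5-dimethoxyphenyl)acrylate
Conditions: BnBr, K2CO3, DMF, 60 °C
Reagents that add atoms: benzyl bromide (6), BrCc1ccccc1
Why: Williamson ether synthesis on the phenoxide; the benzyl ether keeps this ring the more electron-rich one and is removed in the final hydrogenolysis.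

**Step 4**
Reactants: 7 methyl 4-O-benzylsinapate
Product: 8 (E)-3-(4-benzyloxy-3,5-dimethoxyphenyl)prop-2-en-1-ol
Conditions: i-Bu2AlH (2.5 equiv), CH2Cl2, −78 to 0 °C; aqueous potassium sodium tartrate
Reagents that add atoms: none
Why: 1,2-Reduction of the conjugated ester by the aluminium hydride gives the allylic alcohol without touching the alkene or the benzyl ether.

**Step 5**
Reactants: 8 4-O-benzylsinapyl alcohol; 9 chlorotriisopropylsilane
Product: 10 (E)-[3-(4-benzyloxy-3,5-dimethoxyphenyl)prop-2-en-1-yloxy]triisopropylsilane
Conditions: i-Pr3SiCl, imidazole, DMF, rt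
Reagents that add atoms: chlorotriisopropylsilane (9), CC(C)[Si](Cl)(C(C)C)C(C)C
Why: Imidazole-promoted silylation of the primary alcohol under buffered conditions that spare the acid-sensitive, electron-rich cinnamyl system.

**Step 6**
Reactants: 5 methyl (E)-3-(3,5-dimethoxy-4-pivaloyloxyphenyl)acrylate; 10 (E)-4-benzyloxy-3,5-dimethoxycinnamyl triisopropylsilyl ether
Product: 11 methyl (1S,2R,3R,4S)-3-(4-benzyloxy-3,5-dimethoxyphenyl)-2-(3,5-dimethoxy-4-pivaloyloxyphenyl)-4-(triisopropylsilyloxymethyl)cyclobutane-1-carboxylate (all-trans; cyclobutane C3, C4, C1 and C2 become tetralin C1, C2, C3 and C4)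
Conditions: B-aryl oxazaborolidine from the appropriate enantiomer of α,α-diphenylprolinol activated with AlBr3 (25 mol%), [Ir(ppy)2(dtbbpy)]PF6 (1 mol%), 10 (2 equiv), CH2Cl2, −78 °C, 450 nm LEDs
Reagents that add atoms: none
Why: The boron Lewis acid binds the ester carbonyl of 5 and lowers its triplet energy and frontier orbitals, so the excited trivalent-iridium sensitiser passes its energy (Dexter transfer) only to the bound cinnamate; unbound 5 and alkene 10 lie above the sensitiser, which is also too weak an oxidant to make the radical cation of 10. The triplet bonds through its α-carbon to the β-carbon of 10 (tetralin C2–C3), because only this gives a 1,4-diradical with both spins benzylic; after intersystem crossing the two benzylic radicals recombine (tetralin C1–C4), closing the four-membered ring by stepwise diradical recombination, head-to-head. The closest known reaction type is the chiral-Lewis-acid-catalysed, triplet-sensitised enantioselective crossed [2+2] photocycloaddition of cinnamate esters with styrenes. The ester-bearing centre is set by the catalyst, whose aryl groups shield one face of the bound cinnamate in the first bond formation. The silyloxymethyl-bearing centre is set in the same event by the approach that keeps the CH2OSi group away from the ester–Lewis acid complex, and diradicals of the other relative configuration close slowly and revert. The two aryl-bearing centres arise from freely rotating benzylic radicals that close with each aryl trans to its neighbour and to each other, giving the all-trans ring. The step needs cross- over homo-coupling (only the cinnamate is excited and 10 is in excess), head-to-head regiochemistry (benzylic radical stability) and face selectivity (catalyst). The pivalate on the cinnamate ring and the bulky silyl ether on 10 keep the substrates from ionising on the Lewis acid. The prolinol catalyst is a proposal by analogy, and whichever hand gives the drawn configuration of 11 would be used.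

**Step 7**
Reactants: 11 cyclobutane
Product: 12 methyl (1R,2S,3S)-1-(4-benzyloxy-3,5-dimethoxyphenyl)-6,8-dimethoxy-7-pivaloyloxy-2-(triisopropylsilyloxymethyl)-1,2,3,4-tetrahydronaphthalene-3-carboxylate
Conditions: 9-mesityl-10-methylacridinium tetrafluoroborate (5 mol%), PhSSPh (20 mol%), CH2Cl2–(CF3)2CHOH 9:1, 450 nm LEDs, 0 °C, degassed
Reagents that add atoms: none
Why: Proposed new method: the excited acridinium removes one electron from the more electron-rich benzyloxy ring, and the strained C1–C4 bond, aligned with both aryl π-systems, then breaks with the positive charge at C1 (para to the benzyloxy group, remote from the ester) and the spin at C4 beside the pivaloyloxy ring; the ortho carbon of that ring (para to one methoxyl) attacks C1 in a six-membered Friedel–Crafts closure through a half-chair that places the C1 aryl equatorial and trans to the C2 arm, and the C4 radical is finished by hydrogen-atom transfer from PhSH, whose thiyl radical reoxidises the reduced acridine. The closest known reaction types are the 1,6-cyclisation of 1,4-radical cations to 1-aryltetralins in electron-transfer dimerisations of aryl alkenes and acridinium/thiol radical-cation catalysis; C2 and C3 take no part and keep their configuration.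

**Step 8**
Reactants: 12 tetralin ester
Product: 13 (1R,2S,3S)-1-(4-benzyloxy-3,5-dimethoxyphenyl)-3-(hydroxymethyl)-6,8-dimethoxy-2-(triisopropylsilyloxymethyl)-1,2,3,4-tetrahydronaphthalen-7-ol
Conditions: LiAlH4, THF, 0 °C to rt; aqueous NaOH work-up
Reagents that add atoms: none
Why: Hydride reduction converts the methyl ester into the C3 hydroxymethyl group and cleaves the aryl pivalate by attack at its acyl carbon; silyl and benzyl ethers are inert and no stereocentre is epimerisable under these conditions.

**Step 9**
Reactants: 13 tetralin phenol alcohol; 6 benzyl bromide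
Product: 14 (1R,2S,3S)-7-benzyloxy-1-(4-benzyloxy-3,5-dimethoxyphenyl)-3-(benzyloxymethyl)-6,8-dimethoxy-2-(triisopropylsilyloxymethyl)-1,2,3,4-tetrahydronaphthalene
Conditions: NaH (3 equiv), BnBr (3 equiv), Bu4NI (cat.), DMF, 0 °C to rt
Reagents that add atoms: benzyl bromide (6), BrCc1ccccc1
Why: Double Williamson benzylation of the phenoxide and the primary alkoxide; the bulky triisopropylsilyl group should not migrate to the neighbouring alkoxide, so the arms stay differentiated.

**Step 10**
Reactants: 14 tribenzyl silyl ether
Product: 15 [(1R,2S,3S)-7-benzyloxy-1-(4-benzyloxy-3,5-dimethoxyphenyl)-3-(benzyloxymethyl)-6,8-dimethoxy-1,2,3,4-tetrahydronaphthalen-2-yl]methanol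
Conditions: Bu4NF, THF, rt
Reagents that add atoms: none
Why: Fluoride-induced desilylation frees only the C2 arm; benzyl ethers are unaffected.

**Step 11**
Reactants: 15 C2 carbinol; 16 sulfur trioxide–pyridine complex
Product: 18 sodium [(1R,2S,3S)-7-benzyloxy-1-(4-benzyloxy-3,5-dimethoxyphenyl)-3-(benzyloxymethyl)-6,8-dimethoxy-1,2,3,4-tetrahydronaphthalen-2-yl]methyl sulfate, via pyridinium sulfate 17 (not isolated)
Conditions: SO3·pyridine (4 equiv), pyridine, rt; then aqueous NaHCO3
Reagents that add atoms: sulfur trioxide–pyridine complex (16), O=S(=O)([O-])[n+]1ccccc1; sodium hydrogencarbonate, [Na+].OC(=O)[O-]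
Why: O-Sulfation of the only free hydroxyl by the SO3–amine complex; the hydrogencarbonate work-up exchanges pyridinium for sodium and gives a neutral salt that can be chromatographed.

**Step 12**
Reactants: 18 sodium sulfate tribenzyl ether
Product: 20 [(1R,2S,3S)-7-hydroxy-1-(4-hydroxy-3,5-dimethoxyphenyl)-3-(hydroxymethyl)-6,8-dimethoxy-1,2,3,4-tetrahydronaphthalen-2-yl]methyl hydrogen sulfate, via sodium salt of the target 19 (not isolated)
Conditions: H2 (1 atm), Pd/C, MeOH–THF, rt; filter; then 1 M HCl (1.0 equiv), 0 °C, C18 desalting, freeze-drying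
Reagents that add atoms: none
Why: Heterogeneous hydrogenolysis cleaves the two aryl benzyl ethers and the alkyl benzyl ether while the sulfate monoester anion and the arenes are inert; one equivalent of acid in the cold then protonates the sulfate.

## Compound list

1 | sinapic acid | COc1cc(/C=C/C(=O)O)cc(OC)c1O | starting material
2 | methanol | CO | starting material
3 | methyl (E)-3-(4-hydroxy-3,5-dimethoxyphenyl)acrylate | COC(=O)/C=C/c1cc(OC)c(O)c(OC)c1 | intermediate
4 | pivaloyl chloride | CC(C)(C)C(=O)Cl | starting material
5 | methyl (E)-3-(3,5-dimethoxy-4-pivaloyloxyphenyl)acrylate | COC(=O)/C=C/c1cc(OC)c(OC(=O)C(C)(C)C)c(OC)c1 | intermediate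
6 | benzyl bromide | BrCc1ccccc1 | starting material
7 | methyl (E)-3-(4-benzyloxy-3,5-dimethoxyphenyl)acrylate | COC(=O)/C=C/c1cc(OC)c(OCc2ccccc2)c(OC)c1 | intermediate
8 | (E)-3-(4-benzyloxy-3,5-dimethoxyphenyl)prop-2-en-1-ol | OC/C=C/c1cc(OC)c(OCc2ccccc2)c(OC)c1 | intermediate
9 | chlorotriisopropylsilane | CC(C)[Si](Cl)(C(C)C)C(C)C | starting material
10 | (E)-[3-(4-benzyloxy-3,5-dimethoxyphenyl)prop-2-en-1-yloxy]triisopropylsilane | COc1cc(/C=C/CO[Si](C(C)C)(C(C)C)C(C)C)cc(OC)c1OCc1ccccc1 | intermediate
11 | methyl (1S,2R,3R,4S)-3-(4-benzyloxy-3,5-dimethoxyphenyl)-2-(3,5-dimethoxy-4-pivaloyloxyphenyl)-4-(triisopropylsilyloxymethyl)cyclobutane-1-carboxylate | COc1cc(cc(OC)c1OCc1ccccc1)[C@H]1[C@H](CO[Si](C(C)C)(C(C)C)C(C)C)[C@@H](C(=O)OC)[C@@H]1c1cc(OC)c(OC(=O)C(C)(C)C)c(OC)c1 | intermediate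
12 | methyl (1R,2S,3S)-1-(4-benzyloxy-3,5-dimethoxyphenyl)-6,8-dimethoxy-7-pivaloyloxy-2-(triisopropylsilyloxymethyl)-1,2,3,4-tetrahydronaphthalene-3-carboxylate | COc1cc([C@@H]2c3c(cc(OC)c(OC(=O)C(C)(C)C)c3OC)C[C@H](C(=O)OC)[C@H]2CO[Si](C(C)C)(C(C)C)C(C)C)cc(OC)c1OCc1ccccc1 | intermediate
13 | (1R,2S,3S)-1-(4-benzyloxy-3,5-dimethoxyphenyl)-3-(hydroxymethyl)-6,8-dimethoxy-2-(triisopropylsilyloxymethyl)-1,2,3,4-tetrahydronaphthalen-7-ol | COc1cc([C@@H]2c3c(cc(OC)c(O)c3OC)C[C@H](CO)[C@H]2CO[Si](C(C)C)(C(C)C)C(C)C)cc(OC)c1OCc1ccccc1 | intermediate
14 | (1R,2S,3S)-7-benzyloxy-1-(4-benzyloxy-3,5-dimethoxyphenyl)-3-(benzyloxymethyl)-6,8-dimethoxy-2-(triisopropylsilyloxymethyl)-1,2,3,4-tetrahydronaphthalene | COc1cc([C@@H]2c3c(cc(OC)c(OCc4ccccc4)c3OC)C[C@H](COCc3ccccc3)[C@H]2CO[Si](C(C)C)(C(C)C)C(C)C)cc(OC)c1OCc1ccccc1 | intermediate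
15 | [(1R,2S,3S)-7-benzyloxy-1-(4-benzyloxy-3,5-dimethoxyphenyl)-3-(benzyloxymethyl)-6,8-dimethoxy-1,2,3,4-tetrahydronaphthalen-2-yl]methanol | COc1cc([C@@H]2c3c(cc(OC)c(OCc4ccccc4)c3OC)C[C@H](COCc3ccccc3)[C@H]2CO)cc(OC)c1OCc1ccccc1 | intermediate
16 | sulfur trioxide–pyridine complex | O=S(=O)([O-])[n+]1ccccc1 | starting material
17 | pyridinium [(1R,2S,3S)-7-benzyloxy-1-(4-benzyloxy-3,5-dimethoxyphenyl)-3-(benzyloxymethyl)-6,8-dimethoxy-1,2,3,4-tetrahydronaphthalen-2-yl]methyl sulfate | COc1cc([C@@H]2c3c(cc(OC)c(OCc4ccccc4)c3OC)C[C@H](COCc3ccccc3)[C@H]2COS(=O)(=O)[O-])cc(OC)c1OCc1ccccc1.c1cc[nH+]cc1 | intermediate (not isolated)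
18 | sodium [(1R,2S,3S)-7-benzyloxy-1-(4-benzyloxy-3,5-dimethoxyphenyl)-3-(benzyloxymethyl)-6,8-dimethoxy-1,2,3,4-tetrahydronaphthalen-2-yl]methyl sulfate | COc1cc([C@@H]2c3c(cc(OC)c(OCc4ccccc4)c3OC)C[C@H](COCc3ccccc3)[C@H]2COS(=O)(=O)[O-])cc(OC)c1OCc1ccccc1.[Na+] | intermediate
19 | sodium [(1R,2S,3S)-7-hydroxy-1-(4-hydroxy-3,5-dimethoxyphenyl)-3-(hydroxymethyl)-6,8-dimethoxy-1,2,3,4-tetrahydronaphthalen-2-yl]methyl sulfate | COc1cc([C@@H]2c3c(cc(OC)c(O)c3OC)C[C@H](CO)[C@H]2COS(=O)(=O)[O-])cc(OC)c1O.[Na+] | intermediate (not isolated)
20 | [(1R,2S,3S)-7-hydroxy-1-(4-hydroxy-3,5-dimethoxyphenyl)-3-(hydroxymethyl)-6,8-dimethoxy-1,2,3,4-tetrahydronaphthalen-2-yl]methyl hydrogen sulfate | COc1cc([C@@H]2c3c(cc(OC)c(O)c3OC)C[C@H](CO)[C@H]2COS(=O)(=O)O)cc(OC)c1O | target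

## Step count and least certain steps

Total: 12 steps. Longest linear sequence: 11 steps (1, 3, 4, 5, 6, 7, 8, 9, 10, 11, 12).

**Step 7 (ring expansion, proposed new method).**
- What may go wrong: after the C1–C4 bond has opened, the ring-opened radical cation may break C2–C3 as well (cycloreversion to 5 and the radical cation of 10) faster than ring A closes onto C1. The charge may also settle at C4 instead of C1, which would close the other ring and exchange the arms. Further oxidation of the product to a dihydronaphthalene is a third possibility.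
- Fallback (known chemistry; sets out from 7, returns at 15): the cyclobutane is given up and ring B is closed by the classical benzylic-cation Friedel–Crafts reaction.
  - Conjugate reduction of 7 (NaBH4, NiCl2·6H2O, MeOH) should give methyl 3-(4-benzyloxy-3,5-dimethoxyphenyl)propanoate F1. Saponification (LiOH) gives 3-(4-benzyloxy-3,5-dimethoxyphenyl)propanoic acid F2, which is attached to (R)-4-benzyloxazolidin-2-one (pivaloyl chloride, Et3N, then the lithiated auxiliary) as the imide F3.
  - Evans alkylation (NaN(SiMe3)2, tert-butyl bromoacetate, −78 °C) sets the future C3 in the alkylated imide F4. LiBH4 removes the auxiliary to give the hydroxy ester F5, which p-toluenesulfonic acid closes to the (S)-β-benzyl-γ-butyrolactone F6.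
  - Aldol addition of its lithium enolate (LiN(i-Pr)2) to purchased 4-benzyloxy-3,5-dimethoxybenzaldehyde, anti to the benzyl group, gives the carbinol F7 (either carbinol epimer serves). CF3CO2H ionises it, and the benzyl ring closes onto the cation to give the trans,trans aryltetralin lactone F8, whose carbonyl sits on the C2 arm.
  - KOH opens the lactone to the potassium hydroxy carboxylate F9, NaH and benzyl bromide convert it into the benzyl ester benzyl ether F10, and LiAlH4 reduces the ester alone to 15.

**Step 6 (key step).**
- What may go wrong: enantioselectivity may erode through excitation of cinnamate that is not bound to the Lewis acid. The 1,2-disubstituted, very electron-rich alkene 10 may add slowly or with poor control of the silyloxymethyl-bearing centre. The Lewis acid may also ionise or oligomerise 10.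
- Fallback (sets out from 1, returns at 11): the boron catalyst and separate sensitiser are replaced by a chiral-at-metal rhodium Lewis acid that binds a two-point acyl pyrazole and is itself the light absorber.
  - O-Pivaloylation of 1 (pivaloyl chloride, pyridine; aqueous work-up to hydrolyse the mixed anhydride) gives (E)-3-(3,5-dimethoxy-4-pivaloyloxyphenyl)acrylic acid F11.
  - Coupling with 3,5-dimethylpyrazole (N-(3-dimethylaminopropyl)-N′-ethylcarbodiimide hydrochloride, 4-dimethylaminopyridine) gives the N-acylpyrazole F12.
  - Irradiation of F12 with 10 and [Rh(pbt)2(MeCN)2]PF6 (pbt = cyclometalated 5-tert-butyl-2-phenylbenzothiazole; the Λ or Δ form chosen to give the required series) under blue light follows a known type of enantioselective [2+2] photocycloaddition and should give the cyclobutane acylpyrazole F13.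
  - Methanolysis (MeOH, Et3N, 4-dimethylaminopyridine) returns 11.

**Step 12 (global hydrogenolysis beside the sulfate).**
- What may go wrong: the sulfate may be lost by acid-catalysed solvolysis on the catalyst or during protonation, and the alkyl benzyl ether next to the anionic group may cleave slowly.
- Fallback (sets out from 15, returns at 20): the sulfate is carried as a neutral, masked diester.
  - 15 is treated with 1,2-dimethyl-3-[(2,2,2-trichloroethoxy)sulfonyl]imidazolium triflate and 1,2-dimethylimidazole to give the 2,2,2-trichloroethyl sulfate F14, which can be purified on silica.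
  - Pd/C with HCO2NH4 in MeOH then removes the trichloroethyl group reductively and the three benzyl groups by transfer hydrogenolysis, giving the ammonium salt of the target F15, which is protonated as in step 12 to 20.

## Further compounds

F1 | step 7 | methyl 3-(4-benzyloxy-3,5-dimethoxyphenyl)propanoate | COC(=O)CCc1cc(OC)c(OCc2ccccc2)c(OC)c1
F2 | step 7 | 3-(4-benzyloxy-3,5-dimethoxyphenyl)propanoic acid | OC(=O)CCc1cc(OC)c(OCc2ccccc2)c(OC)c1
F3 | step 7 | (4R)-4-benzyl-3-[3-(4-benzyloxy-3,5-dimethoxyphenyl)propanoyl]oxazolidin-2-one | O=C(CCc1cc(OC)c(OCc2ccccc2)c(OC)c1)N1[C@H](Cc2ccccc2)COC1=O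
F4 | step 7 | tert-butyl (3S)-4-[(4R)-4-benzyl-2-oxooxazolidin-3-yl]-3-(4-benzyloxy-3,5-dimethoxybenzyl)-4-oxobutanoate | CC(C)(C)OC(=O)C[C@H](Cc1cc(OC)c(OCc2ccccc2)c(OC)c1)C(=O)N1[C@H](Cc2ccccc2)COC1=O
F5 | step 7 | tert-butyl (3S)-4-(4-benzyloxy-3,5-dimethoxyphenyl)-3-(hydroxymethyl)butanoate | CC(C)(C)OC(=O)C[C@@H](CO)Cc1cc(OC)c(OCc2ccccc2)c(OC)c1
F6 | step 7 | (4S)-4-(4-benzyloxy-3,5-dimethoxybenzyl)dihydrofuran-2(3H)-one | O=C1C[C@H](Cc2cc(OC)c(OCc3ccccc3)c(OC)c2)CO1
F7 | step 7 | (3R,4S)-4-(4-benzyloxy-3,5-dimethoxybenzyl)-3-[(4-benzyloxy-3,5-dimethoxyphenyl)(hydroxy)methyl]dihydrofuran-2(3H)-one (carbinol epimers) | O=C1OC[C@@H](Cc2cc(OC)c(OCc3ccccc3)c(OC)c2)[C@@H]1C(O)c1cc(OC)c(OCc2ccccc2)c(OC)c1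
F8 | step 7 | (1R,2S,3S)-7-benzyloxy-1-(4-benzyloxy-3,5-dimethoxyphenyl)-6,8-dimethoxytetralin 2,3-trans-fused γ-lactone (carbonyl on C2, OCH2 on C3) | COc1cc([C@@H]2c3c(cc(OC)c(OCc4ccccc4)c3OC)C[C@@H]3COC(=O)[C@@H]23)cc(OC)c1OCc1ccccc1
F9 | step 7 | potassium (1R,2S,3S)-7-benzyloxy-1-(4-benzyloxy-3,5-dimethoxyphenyl)-3-(hydroxymethyl)-6,8-dimethoxy-1,2,3,4-tetrahydronaphthalene-2-carboxylate | COc1cc([C@@H]2c3c(cc(OC)c(OCc4ccccc4)c3OC)C[C@H](CO)[C@H]2C(=O)[O-])cc(OC)c1OCc1ccccc1.[K+]
F10 | step 7 | benzyl (1R,2S,3S)-7-benzyloxy-1-(4-benzyloxy-3,5-dimethoxyphenyl)-3-(benzyloxymethyl)-6,8-dimethoxy-1,2,3,4-tetrahydronaphthalene-2-carboxylate | COc1cc([C@@H]2c3c(cc(OC)c(OCc4ccccc4)c3OC)C[C@H](COCc3ccccc3)[C@H]2C(=O)OCc2ccccc2)cc(OC)c1OCc1ccccc1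
F11 | step 6 | (E)-3-(3,5-dimethoxy-4-pivaloyloxyphenyl)acrylic acid | COc1cc(/C=C/C(=O)O)cc(OC)c1OC(=O)C(C)(C)C
F12 | step 6 | (E)-1-(3,5-dimethylpyrazol-1-yl)-3-(3,5-dimethoxy-4-pivaloyloxyphenyl)prop-2-en-1-one | COc1cc(/C=C/C(=O)n2nc(C)cc2C)cc(OC)c1OC(=O)C(C)(C)C
F13 | step 6 | [(1S,2R,3R,4S)-3-(4-benzyloxy-3,5-dimethoxyphenyl)-2-(3,5-dimethoxy-4-pivaloyloxyphenyl)-4-(triisopropylsilyloxymethyl)cyclobutyl](3,5-dimethylpyrazol-1-yl)methanone | COc1cc(cc(OC)c1OCc1ccccc1)[C@H]1[C@H](CO[Si](C(C)C)(C(C)C)C(C)C)[C@@H](C(=O)n5nc(C)cc5C)[C@@H]1c1cc(OC)c(OC(=O)C(C)(C)C)c(OC)c1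
F14 | step 12 | [(1R,2S,3S)-7-benzyloxy-1-(4-benzyloxy-3,5-dimethoxyphenyl)-3-(benzyloxymethyl)-6,8-dimethoxy-1,2,3,4-tetrahydronaphthalen-2-yl]methyl 2,2,2-trichloroethyl sulfate | COc1cc([C@@H]2c3c(cc(OC)c(OCc4ccccc4)c3OC)C[C@H](COCc3ccccc3)[C@H]2COS(=O)(=O)OCC(Cl)(Cl)Cl)cc(OC)c1OCc1ccccc1
F15 | step 12 | ammonium [(1R,2S,3S)-7-hydroxy-1-(4-hydroxy-3,5-dimethoxyphenyl)-3-(hydroxymethyl)-6,8-dimethoxy-1,2,3,4-tetrahydronaphthalen-2-yl]methyl sulfate | COc1cc([C@@H]2c3c(cc(OC)c(O)c3OC)C[C@H](CO)[C@H]2COS(=O)(=O)[O-])cc(OC)c1O.[NH4+]
A1 | alternative 1 | (S)-4-benzyl-3-[(E)-3-(4-hydroxy-3,5-dimethoxyphenyl)acryloyl]oxazolidin-2-one | COc1cc(/C=C/C(=O)N2[C@@H](Cc3ccccc3)COC2=O)cc(OC)c1O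
A2 | alternative 1 | 1-aryl-1,2-dihydronaphthalene-2,3-bis(acyl oxazolidinone) | COc1cc(cc(OC)c1O)[C@@H]2c3c(cc(OC)c(O)c3OC)C=C(C(=O)N4[C@@H](Cc5ccccc5)COC4=O)[C@H]2C(=O)N6[C@@H](Cc7ccccc7)COC6=O
A3 | alternative 2 | 1-(4-benzyloxy-3,5-dimethoxybenzoyl)-3-oxabicyclo[3.1.0]hexan-2-one (single enantiomer as drawn) | O=C(c1cc(OC)c(OCc2ccccc2)c(OC)c1)[C@@]12C[C@@H]1COC2=O
A4 | alternative 2 | cis-fused keto lactone (C1 ketone, lactone carbonyl on C2, OCH2 on C3) | O=C1c2c(cc(OC)c(OCc3ccccc3)c2OC)C[C@@H]2COC(=O)[C@H]12
A5 | alternative 3 | (2S,3S)-4-(4-benzyloxy-3,5-dimethoxyphenyl)-3-(benzyloxymethyl)-2-(tert-butyldiphenylsilyloxymethyl)butanal | O=C[C@H](CO[Si](c1ccccc1)(c1ccccc1)C(C)(C)C)[C@@H](COCc1ccccc1)Cc1cc(OC)c(OCc2ccccc2)c(OC)c1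
A6 | alternative 3 | 2,6-dimethoxyphenol | COc1cccc(OC)c1O
A7 | alternative 3 | 1-(4-hydroxy-3,5-dimethoxyphenyl)tetralin with silyl ether on the C2 arm and benzyl ether on the C3 arm | COc1cc(cc(OC)c1O)[C@@H]2c3c(cc(OC)c(OCc4ccccc4)c3OC)C[C@H](COCc5ccccc5)[C@H]2CO[Si](c6ccccc6)(c7ccccc7)C(C)(C)C
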